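**Retrosynthetic overview**

- Ring numbering used below: O1–O2–C3(H)(CH2CO2Me)–C4H2–C5H2–C6(OMe)(side chain). The enyne is cut at its C(sp)–C(sp2) bond (Sonogashira coupling) into a dioxane bearing a pent-4-ynyl group and an (E)-vinyl iodide.
- The 1,2-dioxane (the only ring) is cut at C5–C6 and at O2–C3 into three components: an orthoester (C6 with its methoxy group and chain), bis(trimethylsilyl) peroxide (O1–O2) and an allylsilane (C3–C5 plus the acetate arm).
- Enabling feature: C6 is a ketal carbon flanked by the methoxy oxygen and O1, so it is a latent peroxycarbenium ion (an electrophilic carbon next to a nucleophilic O–O unit). C3 lies β to the ester carbonyl, so it is a latent Michael acceptor. The C4–C5 ethylene between them is supplied by an allylsilane after a 1,3-shift of its double bond.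
- Order: both ring bonds are made in one flask (C5–C6 first, then O2–C3 closes the ring); the ketal carbon C6 is then equilibrated and the side chain is attached last.

Key step: step 3

Assumption (remark on the chemistry): the ketal configuration of the target (methoxy cis to the acetate arm, 3S,6R) is taken to be the thermodynamically preferred anomer of the 1,2-dioxane (methoxy axial, both carbon chains equatorial); step 4 relies on this.

**Step 1**
Reactants: 1 hex-5-ynenitrile
Product: 3 6,6,6-trimethoxyhex-1-yne (trimethyl orthohex-5-ynoate), via imidate hydrochloride 2 (not isolated)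
Conditions: HCl (g), MeOH (1.1 equiv), Et2O, 0 °C; then MeOH (excess), hexane, rt
Reagents that add atoms: methanol (CO)
Why: Pinner reaction: HCl and methanol convert the nitrile into the imidate hydrochloride, and alcoholysis of this salt with more methanol should give the orthoester with precipitation of ammonium chloride; the terminal alkyne is inert under these cold anhydrous conditions and no stereocentre is formed.

**Step 2**
Reactants: 4 (2E)-3-(trimethylsilyl)prop-2-en-1-ol; 5 trimethyl orthoacetate
Product: 7 methyl 3-(trimethylsilyl)pent-4-enoate (racemic), via ketene acetal 6 (not isolated)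
Conditions: EtCO2H (5 mol %), xylene, 140 °C, MeOH distilled off
Reagents that add atoms: none
Why: Johnson–Claisen rearrangement: acid-catalysed exchange gives the mixed ketene acetal 6, whose [3,3]-sigmatropic shift forms the C–C bond at the silicon-bearing alkene carbon and should give the β-silyl γ,δ-unsaturated ester (an allylsilane); its stereocentre is formed racemic, which is of no consequence because this carbon becomes sp2 in step 3.

**Step 3**
Reactants: 3 6,6,6-trimethoxyhex-1-yne; 7 methyl 3-(trimethylsilyl)pent-4-enoate; 8 bis(trimethylsilyl) peroxide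
Product: 13 methyl 2-[(3S)-6-methoxy-6-(pent-4-yn-1-yl)-1,2-dioxan-3-yl]acetate (both C6 epimers), via perortho ester 9 (not isolated), via silylperoxy enoate 10 (not isolated), via hydroperoxide 11 (not isolated), via conjugated hydroperoxide 12 (not isolated)
Conditions: 3, 8 (1.1 equiv), TMSOTf (5 mol %), CH2Cl2, −78 °C; then 7 (1.2 equiv), −78 °C; then MeOH (3 equiv), chiral bifunctional iminophosphorane–thiourea organocatalyst (BIMP type, tert-leucine-derived, 15 mol %), −78 °C → rt
Reagents that add atoms: none
Why: Proposed new method: TMSOTf should exchange one methoxy group of 3 for the silylperoxy group (9) and then ionise a second methoxy group to a peroxycarbenium ion stabilised by both the methoxy and the peroxy oxygen, which allylsilane 7 attacks through its terminal CH2 (anti-SE2′, Hosomi–Sakurai type) to form the C5–C6 bond and give the (E)-β,γ-unsaturated ester 10. Methanol then frees hydroperoxide 11, and the chiral base shifts the double bond into conjugation (12) and delivers the hydroperoxide oxygen to C3 (oxa-Michael addition), forming the O2–C3 bond and closing the 1,2-dioxane by a 6-exo-trig cyclisation. The closest known reaction types are the Lewis-acid-mediated allylation of peroxycarbenium ions from monoperoxyketals, the amine-mediated cyclisation of hydroperoxy ketals onto enoates to give 3-methoxy-1,2-dioxane-6-acetates, and the iminophosphorane-catalysed enantioselective intramolecular oxa-Michael addition of alcohols to unactivated α,β-unsaturated esters. The C3 stereocentre (S) is set by the catalyst, which binds the enoate through its thiourea and pairs the peroxide anion with its iminophosphoranium N–H so that one enoate face is attacked (the catalyst antipode that gives 3S is to be fixed in a test run), whereas C6 is formed without control and is corrected in step 4. The step needs ionisation of a methoxy group rather than the silylperoxy group (the more basic methoxy oxygen is silylated, and a ketal formed by the reverse order of events is expected to be drawn back by exchange with 8), loss of silicon from the β-silyl cation rather than its capture by the peroxide, and kinetic ring closure, which low temperature and fast protonation of the ester enolate should secure.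

**Step 4**
Reactants: 13 methyl 2-[(3S)-6-methoxy-6-(pent-4-yn-1-yl)-1,2-dioxan-3-yl]acetate (both C6 epimers)
Product: 14 methyl 2-[(3S,6R)-6-methoxy-6-(pent-4-yn-1-yl)-1,2-dioxan-3-yl]acetate
Conditions: CSA (5 mol %), MeOH, 0 °C → rt
Reagents that add atoms: methanol (CO)
Why: Acid-catalysed acetal exchange (anomerisation of a cyclic peroxyketal): reversible loss of methanol from C6 gives the ring peroxycarbenium ion, which recaptures methanol until the more stable epimer predominates, the one with the methoxy group axial (anomeric effect) and the pentynyl and acetate chains equatorial, which is 6R for the fixed 3S centre; C3 carries no ionisable group and should be untouched.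

**Step 5**
Reactants: 15 dec-9-yn-1-ol
Product: 17 10-(trimethylsilyl)dec-9-yn-1-ol, via bis-silyl ether 16 (not isolated)
Conditions: n-BuLi (2.2 equiv), THF, −78 °C; TMSCl (2.5 equiv), −78 °C → rt; then 1 M HCl, rt
Reagents that add atoms: chlorotrimethylsilane (C[Si](C)(C)Cl)
Why: Double deprotonation and silylation of alcohol and alkyne followed by selective hydrolysis of the labile O–Si bond should leave the C-silylated alkyne, which masks the distal terminal alkyne for the Sonogashira coupling.

**Step 6**
Reactants: 17 10-(trimethylsilyl)dec-9-yn-1-ol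
Product: 18 10-(trimethylsilyl)dec-9-ynal
Conditions: TEMPO (10 mol %), PhI(OAc)2 (1.1 equiv), CH2Cl2, rt
Reagents that add atoms: none
Why: Oxoammonium-mediated (TEMPO) oxidation of a primary alcohol, which stops at the aldehyde under anhydrous conditions and leaves the silylalkyne untouched.

**Step 7**
Reactants: 18 10-(trimethylsilyl)dec-9-ynal
Product: 19 [(10E)-11-iodoundec-10-en-1-yn-1-yl]trimethylsilane
Conditions: CrCl2 (6 equiv), CHI3 (2 equiv), THF–dioxane, 0 °C → rt
Reagents that add atoms: iodoform (IC(I)I)
Why: Takai olefination: the geminal dichromium species formed from iodoform and CrCl2 adds to the aldehyde and anti elimination from the preferred adduct should give the vinyl iodide with E geometry, the stereochemical element set here.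

**Step 8**
Reactants: 14 methyl 2-[(3S,6R)-6-methoxy-6-(pent-4-yn-1-yl)-1,2-dioxan-3-yl]acetate; 19 [(10E)-11-iodoundec-10-en-1-yn-1-yl]trimethylsilane
Product: 20 methyl 2-[(3S,6R)-6-methoxy-6-[(6E)-16-(trimethylsilyl)hexadec-6-ene-4,15-diyn-1-yl]-1,2-dioxan-3-yl]acetate
Conditions: Pd(PPh3)4 (5 mol %), CuI (10 mol %), i-Pr2NH (3 equiv), THF (degassed), rt
Reagents that add atoms: none
Why: Sonogashira coupling: oxidative addition of the vinyl iodide, transmetalation of the copper acetylide of 14 and reductive elimination form the C(sp)–C(sp2) bond with retention of the E geometry; the dialkyl peroxyketal is expected to survive Pd(PPh3)4 and triphenylphosphine at room temperature, and the 3S centre, the thermodynamically favoured epimer for a 6R ketal, should not be endangered by the amine.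

**Step 9**
Reactants: 20 methyl 2-[(3S,6R)-6-methoxy-6-[(6E)-16-(trimethylsilyl)hexadec-6-ene-4,15-diyn-1-yl]-1,2-dioxan-3-yl]acetate
Product: 21 methyl 2-[(3S,6R)-6-[(6E)-hexadec-6-ene-4,15-diyn-1-yl]-6-methoxy-1,2-dioxan-3-yl]acetate (target)
Conditions: AgNO3 (10 mol %), MeOH–H2O–CH2Cl2, rt
Reagents that add atoms: none
Why: Silver-catalysed protodesilylation of the alkynylsilane (through the silver acetylide, protonated by the medium) under neutral conditions, which avoids base-induced retro-oxa-Michael opening of the β-peroxy ester and should leave both stereocentres and the E-enyne untouched.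

**Compound list**

1 | hex-5-ynenitrile | C#CCCCC#N | starting material
2 | methyl hex-5-ynimidate hydrochloride | C#CCCCC(OC)=[NH2+].[Cl-] | intermediate
3 | 6,6,6-trimethoxyhex-1-yne | C#CCCCC(OC)(OC)OC | intermediate
4 | (2E)-3-(trimethylsilyl)prop-2-en-1-ol | C[Si](C)(C)/C=C/CO | starting material
5 | trimethyl orthoacetate (1,1,1-trimethoxyethane) | CC(OC)(OC)OC | starting material
6 | trimethyl[(1E)-3-[(1-methoxyethenyl)oxy]prop-1-en-1-yl]silane | C=C(OC)OC/C=C/[Si](C)(C)C | intermediate
7 | methyl 3-(trimethylsilyl)pent-4-enoate (racemic) | COC(=O)CC(C=C)[Si](C)(C)C | intermediate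
8 | bis(trimethylsilyl) peroxide | C[Si](C)(C)OO[Si](C)(C)C | starting material
9 | [(1,1-dimethoxyhex-5-yn-1-yl)peroxy]trimethylsilane | C#CCCCC(OC)(OC)OO[Si](C)(C)C | intermediate
10 | methyl (3E)-6-methoxy-6-[(trimethylsilyl)peroxy]undec-3-en-10-ynoate (racemic) | C#CCCCC(OC)(OO[Si](C)(C)C)C/C=C/CC(=O)OC | intermediate
11 | methyl (3E)-6-hydroperoxy-6-methoxyundec-3-en-10-ynoate (racemic) | C#CCCCC(OC)(OO)C/C=C/CC(=O)OC | intermediate
12 | methyl (2E)-6-hydroperoxy-6-methoxyundec-2-en-10-ynoate (racemic) | C#CCCCC(OC)(OO)CC/C=C/C(=O)OC | intermediate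
13 | methyl 2-[(3S)-6-methoxy-6-(pent-4-yn-1-yl)-1,2-dioxan-3-yl]acetate (both C6 epimers) | C#CCCCC1(OC)CC[C@@H](CC(=O)OC)OO1 | intermediate
14 | methyl 2-[(3S,6R)-6-methoxy-6-(pent-4-yn-1-yl)-1,2-dioxan-3-yl]acetate | C#CCCC[C@]1(OC)CC[C@@H](CC(=O)OC)OO1 | intermediate
15 | dec-9-yn-1-ol | C#CCCCCCCCCO | starting material
16 | trimethyl{[10-(trimethylsilyl)dec-9-yn-1-yl]oxy}silane | C[Si](C)(C)C#CCCCCCCCCO[Si](C)(C)C | intermediate
17 | 10-(trimethylsilyl)dec-9-yn-1-ol | C[Si](C)(C)C#CCCCCCCCCO | intermediate
18 | 10-(trimethylsilyl)dec-9-ynal | C[Si](C)(C)C#CCCCCCCCC=O | intermediate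
19 | [(10E)-11-iodoundec-10-en-1-yn-1-yl]trimethylsilane | C[Si](C)(C)C#CCCCCCCC/C=C/I | intermediate
20 | methyl 2-[(3S,6R)-6-methoxy-6-[(6E)-16-(trimethylsilyl)hexadec-6-ene-4,15-diyn-1-yl]-1,2-dioxan-3-yl]acetate | C[Si](C)(C)C#CCCCCCCC/C=C/C#CCCC[C@]1(OC)CC[C@@H](CC(=O)OC)OO1 | intermediate
21 | methyl 2-[(3S,6R)-6-[(6E)-hexadec-6-ene-4,15-diyn-1-yl]-6-methoxy-1,2-dioxan-3-yl]acetate | C#CCCCCCCC/C=C/C#CCCC[C@]1(OC)CC[C@@H](CC(=O)OC)OO1 | target

**Count**

Total step count: 9. Longest linear sequence: 5 steps (steps 1, 3, 4, 8, 9; the branch through steps 5, 6, 7, 8, 9 is equally long).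

**Steps most likely to fail**

1. Step 3 (the step that bears the label).
   - What may go wrong: ionisation of the perortho ester with loss of the silylperoxy group instead of a methoxy group; capture of the β-silyl cation by the peroxide oxygen (closure of a five-membered ring) instead of loss of silicon; Criegee-type migration in the silylperoxy ketal under the silyl triflate; a sluggish 1,3-proton shift; reversible ring closure or substrate control by the C6 centre eroding the enantioselectivity.
   - Fallback (sets out from 1, comes back at 14; known reactions only, with C3 taken from the chiral pool): Addition of MeMgBr (2.2 equiv, the first equivalent being consumed by the alkyne C–H) to 1 and acidic hydrolysis should give hept-6-yn-2-one F1, which Me2NNH2 converts into its N,N-dimethylhydrazone F2. Double deprotonation (LDA, 2.1 equiv) and opening of commercial (S)-2-[2-(tert-butyldimethylsilyloxy)ethyl]oxirane at its CH2 group by the aza-enolate of the methyl group, followed by hydrolysis of the hydrazone (aqueous CuCl2), should give (9R)-11-[(tert-butyldimethylsilyl)oxy]-9-hydroxyundec-1-yn-6-one F3. Wittig methylenation (Ph3P=CH2) gives (3R)-1-[(tert-butyldimethylsilyl)oxy]-6-methylideneundec-10-yn-3-ol F4, and MsCl/Et3N gives its methanesulfonate F5. Ozonolysis of the 1,1-disubstituted alkene in MeOH–CH2Cl2 at −78 °C (the alkyne reacts far more slowly) gives the hydroperoxy ketal F6. KOtBu/18-crown-6 then closes the ring by intramolecular SN2 displacement of the mesylate by the hydroperoxide (6-exo-tet, inversion, R to S) to the dioxane silyl ether F7. CSA in MeOH removes the silyl ether and equilibrates C6 as in step 4 to the alcohol F8; TEMPO/PhI(OAc)2 in MeCN–H2O gives the acid F9, and Me3SiCHN2 in MeOH–toluene gives 14.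

2. Step 8.
   - What may go wrong: reductive cleavage of the O–O bond by low-valent palladium, by the phosphine or by the copper acetylide; oxidative dimerisation of 14; amine-induced opening of the β-peroxy ester.
   - Fallback (sets out from 1 and 19, comes back at 20): the carbon–carbon coupling is moved in front of the peroxide-forming step. Sonogashira coupling of 1 with 19 under the conditions of step 8 should give the enyne nitrile F10; a Pinner reaction as in step 1 gives the orthoester F11; annulation with 8 and 7 as in step 3 gives the dioxane F12 as its C6 epimers, and equilibration as in step 4 gives 20.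

3. Step 7.
   - What may go wrong: incomplete E selectivity (the Z isomer is not easily removed and would be carried into the target), and over-reduction of the vinyl iodide by excess divalent chromium.
   - Fallback (sets out from 18, comes back at 19): one-carbon homologation of 18 with lithiated (trimethylsilyl)diazomethane (Colvin rearrangement) should give the terminal alkyne F13. Hydrozirconation with Cp2Zr(H)Cl, which adds syn and only to the terminal alkyne, followed by iodinolysis with I2 with retention, gives 19 as the E isomer only.

Further compounds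
F1 | step 3 | hept-6-yn-2-one | CC(=O)CCCC#C
F2 | step 3 | hept-6-yn-2-one N,N-dimethylhydrazone | CN(C)N=C(C)CCCC#C
F3 | step 3 | (9R)-11-[(tert-butyldimethylsilyl)oxy]-9-hydroxyundec-1-yn-6-one | C#CCCCC(=O)CC[C@H](CCO[Si](C)(C)C(C)(C)C)O
F4 | step 3 | (3R)-1-[(tert-butyldimethylsilyl)oxy]-6-methylideneundec-10-yn-3-ol | C#CCCCC(=C)CC[C@H](CCO[Si](C)(C)C(C)(C)C)O
F5 | step 3 | (3R)-1-[(tert-butyldimethylsilyl)oxy]-6-methylideneundec-10-yn-3-yl methanesulfonate | C#CCCCC(=C)CC[C@H](CCO[Si](C)(C)C(C)(C)C)OS(C)(=O)=O
F6 | step 3 | (3R)-1-[(tert-butyldimethylsilyl)oxy]-6-hydroperoxy-6-methoxyundec-10-yn-3-yl methanesulfonate (both C6 epimers) | C#CCCCC(OC)(OO)CC[C@H](CCO[Si](C)(C)C(C)(C)C)OS(C)(=O)=O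
F7 | step 3 | tert-butyl{2-[(3S)-6-methoxy-6-(pent-4-yn-1-yl)-1,2-dioxan-3-yl]ethoxy}dimethylsilane (both C6 epimers) | C#CCCCC1(OC)CC[C@@H](CCO[Si](C)(C)C(C)(C)C)OO1
F8 | step 3 | 2-[(3S,6R)-6-methoxy-6-(pent-4-yn-1-yl)-1,2-dioxan-3-yl]ethan-1-ol | C#CCCC[C@]1(OC)CC[C@@H](CCO)OO1
F9 | step 3 | 2-[(3S,6R)-6-methoxy-6-(pent-4-yn-1-yl)-1,2-dioxan-3-yl]acetic acid | C#CCCC[C@]1(OC)CC[C@@H](CC(=O)O)OO1
F10 | step 8 | (7E)-17-(trimethylsilyl)heptadec-7-ene-5,16-diynenitrile | C[Si](C)(C)C#CCCCCCCC/C=C/C#CCCCC#N
F11 | step 8 | trimethyl[(10E)-17,17,17-trimethoxyheptadec-10-ene-1,12-diyn-1-yl]silane | C[Si](C)(C)C#CCCCCCCC/C=C/C#CCCCC(OC)(OC)OC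
F12 | step 8 | methyl 2-[(3S)-6-methoxy-6-[(6E)-16-(trimethylsilyl)hexadec-6-ene-4,15-diyn-1-yl]-1,2-dioxan-3-yl]acetate (both C6 epimers) | C[Si](C)(C)C#CCCCCCCC/C=C/C#CCCCC1(OC)CC[C@@H](CC(=O)OC)OO1
F13 | step 7 | trimethyl(undeca-1,10-diyn-1-yl)silane | C[Si](C)(C)C#CCCCCCCCC#C
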